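Target: (2S,4S)-7,4'-dihydroxyflavan (2,4-cis) joined through its C4 to C8 of (−)-epicatechin (2R,3R, 2,3-cis).
Cuts: the seven O-benzyl bonds; the upper C4–H (from a C4 carbinol); then, in one operation, lower O1–C8a and lower C8–upper C4; then lower C2–aryl (Grignard plus α-benzyloxy aldehyde), lower C4–C4a (aryllithium plus glycidyl ether) and upper C2–aryl (arylation of a chromone).
Enabling feature: in the lower benzopyran the ether carbon C8a and the interflavan carbon C8 are adjacent atoms of the phloroglucinol ring. They can therefore be the two ends of one aryne: O1 adds to C8a, and the carbanion released at C8 makes the 4→8 bond with fixed regiochemistry.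
Forward order: fluororesorcinol ring, three-carbon chain, catechol ring; separately the upper benzopyranone; then the lower pyran ring and the interflavan bond together; then C4 deoxygenation and debenzylation.
Stereochemistry: lower C3 is bought with (R)-trityl glycidyl ether. Lower C2 is relayed from it by chelation control and kept with retention, because closure occurs at the aryl carbon. Upper C2 comes from rhodium-catalysed asymmetric 1,4-addition, and upper C4 is relayed from upper C2 by pseudo-axial hydride delivery.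

Key step: step 10

Assumption: the (S)-configured biaryl bisphosphine is taken to direct aryl transfer to the same enone face as in Hayashi–Miyaura additions to 2-cyclohexenone, which corresponds to 2S in the flavanone; if the sense were opposite, the antipodal ligand would be used.

Step 1
Reactants: 1 5-fluorobenzene-1,3-diol (5-fluororesorcinol)
Product: 2 1,3-bis(benzyloxy)-5-fluorobenzene
Conditions: BnBr (2.2 equiv), K2CO3, DMF, 60 °C
Reagents that add atoms: benzyl bromide BrCc1ccccc1
Why: Williamson ether synthesis on both phenols, under which the unactivated C–F bond is inert.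

Step 2
Reactants: 2 1,3-bis(benzyloxy)-5-fluorobenzene
Product: 3 1,5-bis(benzyloxy)-2,4-dibromo-3-fluorobenzene
Conditions: NBS (2.05 equiv), MeCN, 0 °C to rt
Reagents that add atoms: N-bromosuccinimide O=C1CCC(=O)N1Br
Why: Electrophilic aromatic bromination, in which both ether groups direct ortho/para to the two equivalent positions flanking fluorine while the position between the two ethers is the more hindered one, as in the well-known 4,6-dibromination of resorcinol diethers.

Step 3
Reactants: 3 1,5-bis(benzyloxy)-2,4-dibromo-3-fluorobenzene; 4 (R)-trityl glycidyl ether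
Product: 6 (R)-1-[4,6-bis(benzyloxy)-3-bromo-2-fluorophenyl]-3-(trityloxy)propan-2-ol, via aryllithium 5 (not isolated)
Conditions: n-BuLi (1.0 equiv), THF, −78 °C; BF3·OEt2, then 4, −78 °C; H2O
Reagents that add atoms: none
Why: Bromine–lithium exchange at one of two equivalent bromides followed by BF3-assisted SN2 opening of the terminal epoxide at its CH2 end, which leaves the stereocentre of 4 untouched and keeps the ortho-fluoroaryllithium below the temperature of LiF loss.

Step 4
Reactants: 6 (R)-1-[4,6-bis(benzyloxy)-3-bromo-2-fluorophenyl]-3-(trityloxy)propan-2-ol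
Product: 7 (R)-1,5-bis(benzyloxy)-2-[2-(benzyloxy)-3-(trityloxy)propyl]-4-bromo-3-fluorobenzene
Conditions: NaH, BnBr, Bu4NI (cat.), THF/DMF, 0 °C to rt
Reagents that add atoms: benzyl bromide BrCc1ccccc1
Why: Williamson benzylation of the secondary alkoxide, which should outrun five-membered SNAr closure onto the unactivated C–F bond at this temperature, and the trityl group cannot migrate as a silyl group would.

Step 5
Reactants: 7 (R)-1,5-bis(benzyloxy)-2-[2-(benzyloxy)-3-(trityloxy)propyl]-4-bromo-3-fluorobenzene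
Product: 8 (R)-2-(benzyloxy)-3-[4,6-bis(benzyloxy)-3-bromo-2-fluorophenyl]propan-1-ol
Conditions: p-TsOH·H2O (cat.), MeOH/CH2Cl2, rt
Reagents that add atoms: none
Why: Acid-catalysed SN1 methanolysis of the trityl ether, mild enough to leave all benzyl ethers in place.

Step 6
Reactants: 8 (R)-2-(benzyloxy)-3-[4,6-bis(benzyloxy)-3-bromo-2-fluorophenyl]propan-1-ol
Product: 9 (R)-2-(benzyloxy)-3-[4,6-bis(benzyloxy)-3-bromo-2-fluorophenyl]propanal
Conditions: TEMPO (cat.), PhI(OAc)2, CH2Cl2, rt
Reagents that add atoms: none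
Why: Oxoammonium (TEMPO) oxidation stops at the aldehyde and is base-free, so the α-alkoxy stereocentre should not epimerise.

Step 7
Reactants: 9 (R)-2-(benzyloxy)-3-[4,6-bis(benzyloxy)-3-bromo-2-fluorophenyl]propanal; 10 1,2-bis(benzyloxy)-4-bromobenzene
Product: 12 (1R,2R)-2-(benzyloxy)-1-[3,4-bis(benzyloxy)phenyl]-3-[4,6-bis(benzyloxy)-3-bromo-2-fluorophenyl]propan-1-ol, via arylmagnesium bromide 11 (not isolated)
Conditions: 10, Mg, THF, 40 °C; added to 9, MgBr2·OEt2, CH2Cl2, −78 °C; aq NH4Cl
Reagents that add atoms: none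
Why: Cram-chelate-controlled Grignard addition, in which magnesium ties the aldehyde oxygen to the α-benzyloxy oxygen in a five-membered chelate and the aryl group attacks from the side of the α-hydrogen, which should give the syn (1R,2R) carbinol with the C1 hydroxyl free and the C2 oxygen already masked.

Step 8
Reactants: 13 7-hydroxy-4H-chromen-4-one
Product: 14 7-(benzyloxy)-4H-chromen-4-one
Conditions: BnBr, K2CO3, acetone, reflux
Reagents that add atoms: benzyl bromide BrCc1ccccc1
Why: Williamson ether synthesis on the single acidic phenol.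

Step 9
Reactants: 14 7-(benzyloxy)-4H-chromen-4-one; 15 [4-(benzyloxy)phenyl]boronic acid
Product: 16 (S)-7-(benzyloxy)-2-[4-(benzyloxy)phenyl]chroman-4-one
Conditions: [Rh(OH)(cod)]2 (cat.), (S)-MeO-F12-BIPHEP = (S)-2,2'-bis[bis(3,4,5-trifluorophenyl)phosphino]-6,6'-dimethoxy-1,1'-biphenyl (cat.), toluene/H2O, 20 °C
Reagents that add atoms: none
Why: Rhodium-catalysed asymmetric 1,4-addition of an arylboronic acid (Hayashi–Miyaura reaction) to a chromone, a known route to enantioenriched flavanones, in which the electron-poor (S)-bisphosphine shields one enone face so that aryl transfer sets C2 as S, and the near-neutral medium avoids retro-oxa-Michael racemisation.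

Step 10
Reactants: 12 (1R,2R)-2-(benzyloxy)-1-[3,4-bis(benzyloxy)phenyl]-3-[4,6-bis(benzyloxy)-3-bromo-2-fluorophenyl]propan-1-ol; 16 (S)-7-(benzyloxy)-2-[4-(benzyloxy)phenyl]chroman-4-one
Product: 20 (2S)-7-(benzyloxy)-2-[4-(benzyloxy)phenyl]-4-{(2R,3R)-3,5,7-tris(benzyloxy)-2-[3,4-bis(benzyloxy)phenyl]chroman-8-yl}chroman-4-ol (C4 epimers of no consequence), via dilithiated fluoroarene 17 (not isolated), via aryne alkoxide 18 (not isolated), via 8-lithioflavan 19 (not isolated)
Conditions: n-BuLi (2.05 equiv), THF (0.02 M), −78 °C; warm to −25 °C; recool to −78 °C, then 16; aq NH4Cl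
Reagents that add atoms: none
Why: Proposed new method: n-BuLi first deprotonates the carbinol and then exchanges the C8 bromine, on warming the ortho-fluoroaryllithium 17 loses LiF to give the C8–C8a aryne 18, the tethered lithium alkoxide adds in the ring plane to C8a (formally 6-exo-dig closure of the lower pyran ring) and thereby returns the carbanion to C8 as 19, which then adds 1,2 to the carbonyl group of 16. The closest known reaction types are the closure of alcohol-tethered arynes to chromans with capture of the neighbouring carbon by an iodine electrophile, the addition of metal amides and thiolates to arynes followed by electrophile capture, and the addition of 8-lithiated benzylated flavan-3-ols to flavan-4-ones; new is their union in one flask with an oxygen nucleophile and a ketone. No bond at C2 or C3 of the lower unit is broken, so the syn (1R,2R) array of 12 passes with retention into the 2,3-cis (2R,3R) pyran that cationic closure through O1–C2 disfavours, and the configuration of the new carbinol centre C4 does not matter because step 11 makes it planar again. Regioselectivity is secured three times: only C8a is within reach of the three-atom tether, the C7 benzyloxy group polarises the aryne so that attack occurs at the distal carbon C8a and charge builds up next to oxygen at C8, and the C3 oxygen is a benzyl ether so that no five-membered ring can form. Chemoselectivity rests on high dilution (intramolecular O-attack against aryllithium–aryne coupling), on exact n-BuLi stoichiometry, and on recooling before 16 is added so that 1,2-addition outruns enolisation and retro-oxa-Michael opening of the flavanone.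

Step 11
Reactants: 20 (2S)-7-(benzyloxy)-2-[4-(benzyloxy)phenyl]-4-{(2R,3R)-3,5,7-tris(benzyloxy)-2-[3,4-bis(benzyloxy)phenyl]chroman-8-yl}chroman-4-ol
Product: 21 (2S,4S)-7-(benzyloxy)-2-[4-(benzyloxy)phenyl]-4-{(2R,3R)-3,5,7-tris(benzyloxy)-2-[3,4-bis(benzyloxy)phenyl]chroman-8-yl}chroman
Conditions: Et3SiH, CF3CO2H, CH2Cl2, −40 to 0 °C
Reagents that add atoms: none
Why: Ionic hydrogenation (SN1 ionisation, then hydride transfer from the silane), closely precedented for 4-aryl-flavan-4-ols, in which the doubly benzylic C4 cation, stabilised by the para 7-benzyloxy group, should take hydride along the pseudo-axial trajectory of the half-chair with the 2-aryl group equatorial, that is on the face of H2, so that the 4-aryl group ends equatorial and cis to the 2-aryl group (4S).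

Step 12
Reactants: 21 (2S,4S)-7-(benzyloxy)-2-[4-(benzyloxy)phenyl]-4-{(2R,3R)-3,5,7-tris(benzyloxy)-2-[3,4-bis(benzyloxy)phenyl]chroman-8-yl}chroman
Product: 22 (2R,3R)-2-(3,4-dihydroxyphenyl)-8-[(2S,4S)-7-hydroxy-2-(4-hydroxyphenyl)chroman-4-yl]chroman-3,5,7-triol
Conditions: H2 (1 atm), Pd(OH)2/C, THF/MeOH, rt
Reagents that add atoms: none
Why: Catalytic hydrogenolysis of all seven benzyl ethers under neutral conditions, the standard unmasking of benzylated oligoflavanoids, under which the cyclic benzylic C–O bonds, the C4–C8 bond and all four stereocentres should persist.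

Compound list
1 | 5-fluorobenzene-1,3-diol | Oc1cc(O)cc(F)c1 | starting material
2 | 1,3-bis(benzyloxy)-5-fluorobenzene | Fc1cc(OCc2ccccc2)cc(OCc2ccccc2)c1 | intermediate
3 | 1,5-bis(benzyloxy)-2,4-dibromo-3-fluorobenzene | Fc1c(Br)c(OCc2ccccc2)cc(OCc2ccccc2)c1Br | intermediate
4 | (R)-2-[(trityloxy)methyl]oxirane ((R)-trityl glycidyl ether) | c1ccccc1C(c1ccccc1)(c1ccccc1)OC[C@H]1CO1 | starting material
5 | 4,6-bis(benzyloxy)-3-bromo-2-fluorophenyllithium | [Li]c1c(F)c(Br)c(OCc2ccccc2)cc1OCc1ccccc1 | intermediate
6 | (R)-1-[4,6-bis(benzyloxy)-3-bromo-2-fluorophenyl]-3-(trityloxy)propan-2-ol | c1ccccc1C(c1ccccc1)(c1ccccc1)OC[C@H](O)Cc1c(F)c(Br)c(OCc2ccccc2)cc1OCc1ccccc1 | intermediate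
7 | (R)-1,5-bis(benzyloxy)-2-[2-(benzyloxy)-3-(trityloxy)propyl]-4-bromo-3-fluorobenzene | c1ccccc1C(c1ccccc1)(c1ccccc1)OC[C@H](OCc1ccccc1)Cc1c(F)c(Br)c(OCc2ccccc2)cc1OCc1ccccc1 | intermediate
8 | (R)-2-(benzyloxy)-3-[4,6-bis(benzyloxy)-3-bromo-2-fluorophenyl]propan-1-ol | OC[C@H](OCc1ccccc1)Cc1c(F)c(Br)c(OCc2ccccc2)cc1OCc1ccccc1 | intermediate
9 | (R)-2-(benzyloxy)-3-[4,6-bis(benzyloxy)-3-bromo-2-fluorophenyl]propanal | O=C[C@H](OCc1ccccc1)Cc1c(F)c(Br)c(OCc2ccccc2)cc1OCc1ccccc1 | intermediate
10 | 1,2-bis(benzyloxy)-4-bromobenzene | Brc1ccc(OCc2ccccc2)c(OCc2ccccc2)c1 | starting material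
11 | 3,4-bis(benzyloxy)phenylmagnesium bromide | Br[Mg]c1ccc(OCc2ccccc2)c(OCc2ccccc2)c1 | intermediate
12 | (1R,2R)-2-(benzyloxy)-1-[3,4-bis(benzyloxy)phenyl]-3-[4,6-bis(benzyloxy)-3-bromo-2-fluorophenyl]propan-1-ol | O[C@H](c1ccc(OCc2ccccc2)c(OCc2ccccc2)c1)[C@H](OCc1ccccc1)Cc1c(F)c(Br)c(OCc2ccccc2)cc1OCc1ccccc1 | intermediate
13 | 7-hydroxy-4H-chromen-4-one | O=c1ccoc2cc(O)ccc12 | starting material
14 | 7-(benzyloxy)-4H-chromen-4-one | O=c1ccoc2cc(OCc3ccccc3)ccc12 | intermediate
15 | [4-(benzyloxy)phenyl]boronic acid | OB(O)c1ccc(OCc2ccccc2)cc1 | starting material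
16 | (S)-7-(benzyloxy)-2-[4-(benzyloxy)phenyl]chroman-4-one | c1ccccc1COc1ccc([C@@H]2CC(=O)c3ccc(OCc4ccccc4)cc3O2)cc1 | intermediate
17 | lithium alkoxide of 12 with lithium in place of bromine (dilithiated fluoroarene) | [Li]O[C@H](c1ccc(OCc2ccccc2)c(OCc2ccccc2)c1)[C@H](OCc1ccccc1)Cc1c(F)c([Li])c(OCc2ccccc2)cc1OCc1ccccc1 | intermediate
18 | lithium (1R,2R)-alkoxide bearing the 3,5-bis(benzyloxy)-substituted aryne (aryne alkoxide) | [Li]O[C@H](c1ccc(OCc2ccccc2)c(OCc2ccccc2)c1)[C@H](OCc1ccccc1)CC1=C(OCc2ccccc2)C=C(OCc2ccccc2)C#C1 | intermediate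
19 | (2R,3R)-3,5,7-tris(benzyloxy)-2-[3,4-bis(benzyloxy)phenyl]chroman-8-yllithium | [Li]c1c(OCc2ccccc2)cc(OCc2ccccc2)c2c1O[C@H](c1ccc(OCc3ccccc3)c(OCc3ccccc3)c1)[C@H](OCc1ccccc1)C2 | intermediate
20 | (2S)-7-(benzyloxy)-2-[4-(benzyloxy)phenyl]-4-{(2R,3R)-3,5,7-tris(benzyloxy)-2-[3,4-bis(benzyloxy)phenyl]chroman-8-yl}chroman-4-ol, C4 not defined | O(Cc1ccccc1)c1ccc([C@@H]2CC(O)(c3c(OCc4ccccc4)cc(OCc4ccccc4)c4c3O[C@H](c3ccc(OCc5ccccc5)c(OCc5ccccc5)c3)[C@H](OCc3ccccc3)C4)c3ccc(OCc4ccccc4)cc3O2)cc1 | intermediate
21 | (2S,4S)-7-(benzyloxy)-2-[4-(benzyloxy)phenyl]-4-{(2R,3R)-3,5,7-tris(benzyloxy)-2-[3,4-bis(benzyloxy)phenyl]chroman-8-yl}chroman | O(Cc1ccccc1)c1ccc([C@@H]2C[C@H](c3c(OCc4ccccc4)cc(OCc4ccccc4)c4c3O[C@H](c3ccc(OCc5ccccc5)c(OCc5ccccc5)c3)[C@H](OCc3ccccc3)C4)c3ccc(OCc4ccccc4)cc3O2)cc1 | intermediate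
22 | (2R,3R)-2-(3,4-dihydroxyphenyl)-8-[(2S,4S)-7-hydroxy-2-(4-hydroxyphenyl)chroman-4-yl]chroman-3,5,7-triol | Oc1ccc([C@@H]2C[C@H](c3c(O)cc(O)c4c3O[C@H](c3ccc(O)c(O)c3)[C@H](O)C4)c3ccc(O)cc3O2)cc1 | target

Total step count: 12. Longest linear sequence: 10 (steps 1 to 7, then 10 to 12).

Steps most likely to fail

Step 10. What may go wrong:
- coupling of an aryllithium with the aryne of a second molecule;
- hydride transfer from the carbinol C–H to the aryne in place of O-attack;
- anionic rearrangement of the neighbouring benzyl ether during the warm phase;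
- enolisation of the flavanone in place of 1,2-addition.

The fallback separates the events and uses known chemistry only. It sets out from 12 and comes back at 20. Treatment of 12 with KH in THF/DMF at 60 °C should close the pyran ring by intramolecular SNAr. The two benzyloxy groups are meta to the C–F carbon, and the ortho bromine stabilises the addition intermediate. This gives (2R,3R)-3,5,7-tris(benzyloxy)-2-[3,4-bis(benzyloxy)phenyl]-8-bromochroman F1. Bromine–lithium exchange on it (n-BuLi, THF, −78 °C) then gives 19 at a temperature it tolerates, and addition of 16 gives 20.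

Step 7. What may go wrong: incomplete chelation in the presence of THF, and hence poor facial selectivity at the aldehyde. The fallback moves the stereocontrol from C–C bond formation to a ketone reduction. It sets out from 9 (with 11 made from 10) and comes back at 12. Unselective addition of 11 to 9 gives the C1-epimeric carbinol mixture F2. Dess–Martin periodinane converts both epimers into (R)-2-(benzyloxy)-1-[3,4-bis(benzyloxy)phenyl]-3-[4,6-bis(benzyloxy)-3-bromo-2-fluorophenyl]propan-1-one F3. Reduction with the bulky, non-chelating hydride KBH(s-Bu)3 in THF at −78 °C should follow the polar Felkin–Anh model (hydride anti to the C–OBn bond) and deliver the syn (1R,2R) carbinol 12.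

Step 11. What may go wrong: poor facial selectivity of hydride transfer to the crowded cation, or acid-induced opening of a benzylic pyran C–O bond. The fallback replaces hydride transfer by surface hydrogenation. It sets out from 20 and comes back at 22. Catalytic p-TsOH in toluene at rt should dehydrate 20 (E1) to the 4-arylflav-3-ene F4. Hydrogenation over Pd(OH)2/C adds hydrogen syn from the face opposite the 2-aryl group, which gives the 2,4-cis arrangement. The same operation removes the seven benzyl groups and gives 22.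

Further compounds
F1 | step 10 | (2R,3R)-3,5,7-tris(benzyloxy)-2-[3,4-bis(benzyloxy)phenyl]-8-bromochroman | Brc1c(OCc2ccccc2)cc(OCc2ccccc2)c2c1O[C@H](c1ccc(OCc3ccccc3)c(OCc3ccccc3)c1)[C@H](OCc1ccccc1)C2
F2 | step 7 | (2R)-2-(benzyloxy)-1-[3,4-bis(benzyloxy)phenyl]-3-[4,6-bis(benzyloxy)-3-bromo-2-fluorophenyl]propan-1-ol, mixture of C1 epimers | OC(c1ccc(OCc2ccccc2)c(OCc2ccccc2)c1)[C@H](OCc1ccccc1)Cc1c(F)c(Br)c(OCc2ccccc2)cc1OCc1ccccc1
F3 | step 7 | (R)-2-(benzyloxy)-1-[3,4-bis(benzyloxy)phenyl]-3-[4,6-bis(benzyloxy)-3-bromo-2-fluorophenyl]propan-1-one | O=C(c1ccc(OCc2ccccc2)c(OCc2ccccc2)c1)[C@H](OCc1ccccc1)Cc1c(F)c(Br)c(OCc2ccccc2)cc1OCc1ccccc1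
F4 | step 11 | (2S)-7-(benzyloxy)-2-[4-(benzyloxy)phenyl]-4-{(2R,3R)-3,5,7-tris(benzyloxy)-2-[3,4-bis(benzyloxy)phenyl]chroman-8-yl}-2H-chromene | O(Cc1ccccc1)c1ccc([C@@H]2C=C(c3c(OCc4ccccc4)cc(OCc4ccccc4)c4c3O[C@H](c3ccc(OCc5ccccc5)c(OCc5ccccc5)c3)[C@H](OCc3ccccc3)C4)c3ccc(OCc4ccccc4)cc3O2)cc1
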